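**Retrosynthetic overview**

1. The enabling feature (germacrane numbering) is the 1,5-diene C10=C1–C2–C3–C4=C5 inside the ten-membered ring C1–C10, with both alkenes ring-cis and C1=C10 conjugated with the C14 ester; its central σ-bond C2–C3 is the bond a [3,3] shift makes.
2. Key disconnection: C2–C3 by Cope rearrangement of a cis-2-vinyl-3-isopropenyl-7-oxabicyclo[2.2.1]heptane (alkenyl groups on C10 and C5, C14 ester on C10, temporary oxygen bridge C9–O–C6 whose oxygen later becomes the C9 acetate oxygen); the bicycle allows only a boat transition state and supplies strain release.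
3. After it: acylative opening of the bridge at allylic C6 with capture by the C7 acrylate (trans α-methylene lactone plus C9 acetate in one operation), then SeO2 oxidation of C15.
4. Before it: Diels–Alder of an (S)-butenolide ester (C10=C5 dienophile; its lactone is the masked cis-alkenyl pair and the chiral controller) with 1-silyloxybutadiene; directed epoxidation and selenium transposition (C8–O); iodoetherification (bridge); radical alkynylation (C7); lactone converted to vinyl and isopropenyl.
5. Ring order: butenolide → cyclohexene C5–C10 → oxygen bridge (tetrahydrofuran) → butenolide opened → ten-membered ring → α-methylene γ-lactone (bridge lost).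

Key step: step 13

Remark: germacrane numbering is used for all intermediates (ring C1–C10, lactone carbons C11–C13, ester carbon C14 on C10, C15 on C4); "ring-cis" means that the two ring neighbours of an alkene are cis, and "exo" means syn to the oxygen bridge.

**Route**

Step 1
Reactants: 1 (S)-2-methyloxirane; 2 dimethyl malonate
Product: 3 methyl (5S)-5-methyl-2-oxooxolane-3-carboxylate
Conditions: NaOMe (1.0 equiv), MeOH, 0 → 65 °C; then aq. HCl
Reagents that add atoms: none
Why: Malonate anion opens the epoxide at the unsubstituted carbon (SN2, the stereocentre is not touched) and the alkoxide lactonises onto one ester (classical malonate–epoxide γ-lactone synthesis), so the (S) centre of 1 becomes the oxygen-bearing lactone carbon.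

Step 2
Reactants: 3 methyl (5S)-5-methyl-2-oxooxolane-3-carboxylate
Product: 5 methyl (5S)-5-methyl-2-oxo-2,5-dihydrofuran-3-carboxylate, via selenide 4 (not isolated)
Conditions: NaH, PhSeCl, THF, 0 °C; then H2O2 (30 %), CH2Cl2, 0 → 25 °C
Reagents that add atoms: none
Why: α-Selenenylation of the doubly activated lactone enolate and selenoxide syn-elimination toward the only β-hydrogens (ring CH2) should give the butenolide ester without involving the stereocentre.

Step 3
Reactants: 5 methyl (5S)-5-methyl-2-oxo-2,5-dihydrofuran-3-carboxylate; 6 (E)-1-(trimethylsilyloxy)buta-1,3-diene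
Product: 8 cis-fused bicyclic lactone alcohol (cyclohexene C5–C10 with C9-OH), via silyl ether 7 (not isolated)
Conditions: PhMe, 60 °C; then citric acid, MeOH, 0 °C
Reagents that add atoms: none
Why: Normal-demand Diels–Alder reaction in which the siloxy-bearing diene terminus bonds to the doubly acceptor-substituted carbon (future C10), the diene approaches anti to the methyl of the butenolide and endo to the ring carbonyl, so that C10, C5 and C9 are set from the (S) centre with the C9 oxygen cis to the lactone ring; mild acid methanolysis then frees the alcohol.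

Step 4
Reactants: 8 cis-fused bicyclic lactone alcohol
Product: 9 cis-epoxy alcohol (C7–C8 oxirane syn to C9-OH)
Conditions: VO(acac)2 (5 mol %), t-BuOOH, CH2Cl2, 0 → 25 °C
Reagents that add atoms: tert-butyl hydroperoxide (CC(C)(C)OO)
Why: Hydroxyl-directed vanadium-catalysed epoxidation of the cyclic allylic alcohol delivers oxygen to the alkene face syn to the OH, which sets the C8–O bond cis to the C9–O bond.

Step 5
Reactants: 9 cis-epoxy alcohol
Product: 11 allylic cis-diol (C8-OH and C9-OH cis with C6=C7 alkene), via hydroxy selenide 10 (not isolated)
Conditions: PhSeH, Et3N (cat.), EtOH, 25 °C; then H2O2 (30 %), THF, 0 → 25 °C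
Reagents that add atoms: none
Why: Selenolate should open the epoxide trans-diaxially at the carbon remote from the hydroxyl (C7), and selenoxide syn-elimination can only run toward the C6 methylene, so this organoselenium epoxide-to-allylic-alcohol transposition leaves the cis-diol intact and moves the alkene to C6=C7.

Step 6
Reactants: 11 allylic cis-diol
Product: 12 iodo-7-oxabicyclo[2.2.1]heptane lactone (bridge C9–O–C6 and iodine on C7)
Conditions: N-iodosuccinimide, NaHCO3, MeCN, 0 °C, dark
Reagents that add atoms: N-iodosuccinimide (O=C1CCC(=O)N1I)
Why: Iodoetherification of a cyclohex-3-enol to a 7-oxabicyclo[2.2.1]heptane, in which the iodonium forms on the face opposite to the C9 hydroxyl and that oxygen adds transannularly to C6, so the bridge is cis to the C8 hydroxyl and the lactone (C6 set, to be inverted in step 14) and iodine ends on C7.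

Step 7
Reactants: 12 iodo-7-oxabicyclo[2.2.1]heptane lactone
Product: 14 exo-ethynyl bridged lactone alcohol, via silylalkyne 13 (not isolated)
Conditions: Me3SiC≡CSO2Ph, (Bu3Sn)2, hν (sunlamp), PhH, 40 °C; then Bu4NF, AcOH, THF, 0 °C
Reagents that add atoms: phenyl 2-(trimethylsilyl)ethynyl sulfone (C[Si](C)(C)C#CS(=O)(=O)c1ccccc1)
Why: Tin-mediated radical alkynylation in which the secondary C7 radical adds to the sulfonyl-bearing alkyne carbon and expels the sulfonyl radical; like other 2-norbornyl-type radicals it should be trapped on the exo face, setting C7 with the alkyne cis to the C8 oxygen whatever the configuration of the iodide, and buffered fluoride then removes the silyl group.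

Step 8
Reactants: 14 exo-ethynyl bridged lactone alcohol
Product: 15 C8 isobutyrate
Conditions: (i-PrCO)2O, DMAP (cat.), pyridine, CH2Cl2, 0 → 25 °C
Reagents that add atoms: isobutyric anhydride (CC(C)C(=O)OC(=O)C(C)C)
Why: DMAP-catalysed acylation of the only free hydroxyl installs the isobutyrate of the target, which also protects the C8 oxygen during the following steps.

Step 9
Reactants: 15 C8 isobutyrate
Product: 17 exo-vinyl hydroxyethyl oxabicycle, via lactol 16 (not isolated)
Conditions: i-Bu2AlH (1.1 equiv), CH2Cl2, −78 °C; then Ph3P=CH2 (MePPh3Br, KN(SiMe3)2), THF, 0 °C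
Reagents that add atoms: methyltriphenylphosphonium bromide (C[P+](c1ccccc1)(c1ccccc1)c1ccccc1.[Br-])
Why: At −78 °C the aluminium hydride should reduce the lactone (more electrophilic than the neopentyl methyl ester and the branched isobutyrate) only to the lactol, and Wittig methylenation of its open hydroxy-aldehyde form gives the vinyl group on quaternary C10 and frees the secondary alcohol without touching a stereocentre.

Step 10
Reactants: 17 exo-vinyl hydroxyethyl oxabicycle
Product: 18 exo-acetyl compound
Conditions: Dess–Martin periodinane, NaHCO3, CH2Cl2, 0 → 25 °C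
Reagents that add atoms: none
Why: Buffered Dess–Martin oxidation of the only free alcohol gives the methyl ketone under non-epimerising conditions and removes the stereocentre that served as chiral controller.

Step 11
Reactants: 18 exo-acetyl compound
Product: 19 cis-exo-vinyl/isopropenyl oxabicycle
Conditions: Zn, CH2Br2, TiCl4, THF/CH2Cl2, 0 → 25 °C
Reagents that add atoms: dibromomethane (BrCBr)
Why: Lombardo–Takai methylenation with a non-basic gem-dimetal reagent should convert the enolisable ketone into the 1,1-disubstituted alkene without epimerising C5 and without attacking the esters, completing the cis-alkenyl pair.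

Step 12
Reactants: 19 cis-exo-vinyl/isopropenyl oxabicycle
Product: 20 acrylate-bearing Cope substrate
Conditions: Pd(OAc)2 (2 mol %), 2-(diphenylphosphino)pyridine, MeSO3H, CO (30 bar), MeOH, 45 °C
Reagents that add atoms: carbon monoxide ([C-]#[O+]); methanol (CO)
Why: Palladium-catalysed Markovnikov hydromethoxycarbonylation of the terminal alkyne (a catalyst system known to give 2-substituted acrylates) builds the C11(=C13)–C12 acrylate on C7, while the simple alkenes react far more slowly.

Step 13
Reactants: 20 acrylate-bearing Cope substrate
Product: 21 6,9-epoxy-bridged germacra-1(10),4-diene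
Conditions: PhMe (0.01 M), BHT, 120 °C, sealed tube
Reagents that add atoms: none
Why: Thermal [3,3]-sigmatropic (Cope) rearrangement: the exo vinyl on C10 and the exo isopropenyl on C5 are held eclipsed across the C5–C10 bond of the 7-oxabicyclo[2.2.1]heptane and lie over the small oxygen bridge, so the array C2=C1–C10–C5–C4=C3 can only reach a boat transition state in which C2–C3 forms while C5–C10 breaks; the closest known reaction types are the Cope rearrangement of cis-1,2-divinylcyclobutanes and -cyclopentanes to cis,cis-cycloalka-1,5-dienes and the elemane–germacrane Cope equilibrium. The new bond closes the ten-membered carbocycle C1–C10 (a nine-membered oxacycle when counted through the bridge) by concerted ring expansion of the five-membered ring C5–C6–O–C9–C10, not by end-to-end cyclisation. No stereocentre is made and those at C5 and C10 are erased, which is why only the cis relation of the two alkenyl groups had to be secured; the boat places C6 and C9 pseudoaxial, so C3 ends cis to C6 and C2 cis to C9 with the ester on C10 trans to C2, the ring-cis, ring-cis pattern of the target. The step needs this geometric selectivity and a favourable equilibrium: the first is secured by the bicyclic lock, since a chair transition state is out of reach and a trans alkene would be badly strained in the nine-membered oxacycle, the second by release of oxanorbornane strain, by conjugation of the new C1=C10 bond with the C14 ester and by loss of the congested quaternary centre. The acrylate on C7 is a bystander, kept from oligomerising by dilution and a radical inhibitor.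

Step 14
Reactants: 21 6,9-epoxy-bridged germacra-1(10),4-diene
Product: 22 15-deoxy target (trans α-methylene lactone with C9 acetate)
Conditions: Ac2O, Sc(OTf)3 (5 mol %), CH2Cl2, −20 → 0 °C
Reagents that add atoms: acetic anhydride (CC(=O)OC(C)=O)
Why: Proposed new method: Lewis-acid-activated acetic anhydride should acylate the bridging ether oxygen, the C6–O bond then ionises because C6 is allylic to the electron-rich C4=C5 bond (C9 is deactivated by the enoate and flanked by the acyloxy carbon), and the carbonyl oxygen of the neighbouring C7 acrylate ester captures C6 from the face opposite to the departing, still tethered C9 acetoxy oxygen, which after O-demethylation by acetate gives the trans-fused α-methylene lactone with inversion at C6 and the C9 acetate with retention; the closest known reaction types are the Lewis acid/anhydride acylative cleavage of tetrahydrofurans and 7-oxabicyclo[2.2.1]heptanes and the halolactonisation of alkyl esters with loss of the alkyl group.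

Step 15
Reactants: 22 15-deoxy target
Product: 23 target CNP0242134.4
Conditions: SeO2 (0.3 equiv), t-BuOOH, CH2Cl2, 0 → 25 °C
Reagents that add atoms: tert-butyl hydroperoxide (CC(C)(C)OO)
Why: SeO2 allylic oxidation (ene reaction, then [2,3]-sigmatropic shift) should pick the C15 methyl, the alkyl group trans to C6 on the only electron-rich trisubstituted alkene, and the [2,3] step returns C4=C5 with the hydroxymethyl group trans to C6, the geometry already present, while the enoate and the α-methylene lactone are too electron-poor to react.

**Compound list**

1 | (S)-2-methyloxirane ((S)-propylene oxide) | C[C@H]1CO1 | starting material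
2 | dimethyl malonate | COC(=O)CC(=O)OC | starting material
3 | methyl (5S)-5-methyl-2-oxooxolane-3-carboxylate (C3 epimers) | COC(=O)C1C[C@H](C)OC1=O | intermediate
4 | methyl (5S)-5-methyl-2-oxo-3-(phenylselanyl)oxolane-3-carboxylate | COC(=O)C1([Se]c2ccccc2)C[C@H](C)OC1=O | intermediate
5 | methyl (5S)-5-methyl-2-oxo-2,5-dihydrofuran-3-carboxylate | COC(=O)C1=C[C@H](C)OC1=O | intermediate
6 | (E)-1-(trimethylsilyloxy)buta-1,3-diene | C=C/C=C/O[Si](C)(C)C | starting material
7 | Diels–Alder adduct silyl ether: cis-fused methyl (3S)-3-methyl-1-oxo-7-(trimethylsilyloxy)-3,3a,4,7-tetrahydro-2-benzofuran-7a(1H)-carboxylate; silyloxy group cis to the lactone ring; 3-methyl trans to the C3a–C4 bond | COC(=O)[C@]12[C@@H](O[Si](C)(C)C)C=CC[C@H]1[C@H](C)OC2=O | intermediate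
8 | cis-fused bicyclic lactone alcohol (7-hydroxy analogue of 7; germacrane C9-OH cis to the lactone ring) | COC(=O)[C@]12[C@@H](O)C=CC[C@H]1[C@H](C)OC2=O | intermediate
9 | cis-epoxy alcohol (oxirane on germacrane C7–C8, oxygen cis to the C9-OH) | COC(=O)[C@]12[C@@H](O)[C@H]3O[C@H]3C[C@H]1[C@H](C)OC2=O | intermediate
10 | hydroxy selenide (C8-OH and C9-OH cis; C7-SePh trans to C8-OH) | COC(=O)[C@]12[C@@H](O)[C@@H](O)[C@H]([Se]c3ccccc3)C[C@H]1[C@H](C)OC2=O | intermediate
11 | allylic cis-diol (C8-OH, C9-OH and lactone ring all cis; C6=C7 alkene) | COC(=O)[C@]12[C@@H](O)[C@@H](O)C=C[C@H]1[C@H](C)OC2=O | intermediate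
12 | iodo-7-oxabicyclo[2.2.1]heptane lactone (bridge C9–O–C6; lactone ring and C8-OH exo; C7-I endo) | COC(=O)[C@]12[C@@H]3[C@@H](O)[C@H](I)[C@@H](O3)[C@H]1[C@H](C)OC2=O | intermediate
13 | exo-(trimethylsilylethynyl) bridged lactone alcohol (alkyne on C7 cis to C8-OH) | COC(=O)[C@]12[C@@H]3[C@@H](O)[C@@H](C#C[Si](C)(C)C)[C@@H](O3)[C@H]1[C@H](C)OC2=O | intermediate
14 | exo-ethynyl bridged lactone alcohol | COC(=O)[C@]12[C@@H]3[C@@H](O)[C@@H](C#C)[C@@H](O3)[C@H]1[C@H](C)OC2=O | intermediate
15 | C8 isobutyrate of 14 | COC(=O)[C@]12[C@@H]3[C@@H](OC(=O)C(C)C)[C@@H](C#C)[C@@H](O3)[C@H]1[C@H](C)OC2=O | intermediate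
16 | lactol of 15 (anomeric mixture) | COC(=O)[C@]12[C@@H]3[C@@H](OC(=O)C(C)C)[C@@H](C#C)[C@@H](O3)[C@H]1[C@H](C)OC2O | intermediate
17 | methyl 2-exo-ethenyl-5-exo-ethynyl-3-exo-[(1S)-1-hydroxyethyl]-6-exo-(2-methylpropanoyloxy)-7-oxabicyclo[2.2.1]heptane-2-carboxylate (ester endo) | C=C[C@@]1(C(=O)OC)[C@@H]2[C@@H](OC(=O)C(C)C)[C@@H](C#C)[C@@H](O2)[C@H]1[C@H](C)O | intermediate
18 | 3-exo-acetyl analogue of 17 | C=C[C@@]1(C(=O)OC)[C@@H]2[C@@H](OC(=O)C(C)C)[C@@H](C#C)[C@@H](O2)[C@H]1C(C)=O | intermediate
19 | 3-exo-(prop-1-en-2-yl) analogue (cis-exo-vinyl/isopropenyl pair) | C=C[C@@]1(C(=O)OC)[C@@H]2[C@@H](OC(=O)C(C)C)[C@@H](C#C)[C@@H](O2)[C@H]1C(C)=C | intermediate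
20 | Cope substrate: 5-exo-(3-methoxy-3-oxoprop-1-en-2-yl) analogue of 19 | C=C[C@@]1(C(=O)OC)[C@@H]2[C@@H](OC(=O)C(C)C)[C@@H](C(=C)C(=O)OC)[C@@H](O2)[C@H]1C(C)=C | intermediate
21 | 6,9-epoxy-bridged germacra-1(10),4-diene: methyl 6-methyl-9-(3-methoxy-3-oxoprop-1-en-2-yl)-10-(2-methylpropanoyloxy)-11-oxabicyclo[6.2.1]undeca-2,6-diene-2-carboxylate; both ring alkenes ring-cis; acrylate and isobutyrate cis to each other and trans to the two ring bonds at the bridgeheads | COC(=O)/C1=C/CC/C(C)=C\[C@H]2[C@H](C(=C)C(=O)OC)[C@H](OC(=O)C(C)C)[C@@H]1O2 | intermediate
22 | 15-deoxy target (23 with CH3 in place of CH2OH on C4; trans-fused α-methylene lactone; C9 acetate; C8 isobutyrate) | C=C1C(=O)O[C@@H]2/C=C(/C)CC/C=C(/C(=O)OC)[C@@H](OC(C)=O)[C@@H](OC(=O)C(C)C)[C@@H]12 | intermediate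
23 | CNP0242134.4 | C=C1C(=O)O[C@@H]2/C=C(/CO)CC/C=C(/C(=O)OC)[C@@H](OC(C)=O)[C@@H](OC(=O)C(C)C)[C@@H]12 | target

**Step count and risks**

Total step count: 15. Longest linear sequence: 15 steps (from 1).

Steps most likely to fail:

First, step 14 (Proposed new method). The C6 allyl cation may be captured by external acetate instead of the neighbouring ester, facial control at C6 may be lost, or the allylic system may transpose toward C4. The fallback uses known chemistry and sets out from 21: plain acetolysis of the allylic cyclic ether with Ac2O and catalytic FeCl3 in CH2Cl2 at −20 °C should give the open 6,9-diacetate F1 (backside attack of acetate at C6, the C9 oxygen staying in place as acetate). K2CO3 in MeOH at 0 °C should then remove the less hindered allylic C6 acetate, and the freed alkoxide closes onto the neighbouring methyl acrylate. This comes back to the route at 22.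

Second, step 9. Hydride may attack the geminal methyl ester or the isobutyrate in competition with the lactone (over-reduction). The fallback sets out from 15: ring-opening of the lactone with MeNHOMe·HCl and Me3Al (CH2Cl2, 0 °C; lactones react much faster than hindered esters) should give the Weinreb amide F2. i-Bu2AlH (THF, −78 °C) stops at the aldehyde stage of such amides and should deliver lactol 16, and the Wittig methylenation of step 9 comes back to the route at 17.

Third, step 13. The acrylate may oligomerise or enter ene chemistry at the temperature the sigmatropic shift needs, or the rearrangement may start in an uncontrolled way during the warm carbonylation of step 12. The fallback sets out from 19 and moves the rearrangement one stage earlier: heating 19 (PhMe, BHT, 110 °C) should give the bridged enyne F3, and the hydromethoxycarbonylation of step 12 carried out on F3 comes back to the route at 21.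

Further compounds
F1 | step 14 | open 6,9-diacetate: methyl acrylate-bearing germacra-1(10),4-diene with C6-OAc (inverted) and C9-OAc | COC(=O)/C1=C/CC/C(C)=C\[C@@H](OC(C)=O)[C@H](C(=C)C(=O)OC)[C@H](OC(=O)C(C)C)[C@@H]1OC(C)=O
F2 | step 9 | Weinreb amide from lactone opening of 15 (N-methoxy-N-methylcarboxamide on C10; free 1-hydroxyethyl on C5) | CON(C)C(=O)[C@@]1(C(=O)OC)[C@@H]2[C@@H](OC(=O)C(C)C)[C@@H](C#C)[C@@H](O2)[C@H]1[C@H](C)O
F3 | step 13 | 6,9-epoxy-bridged germacra-1(10),4-diene with ethynyl on C7 (Cope product of 19) | COC(=O)/C1=C/CC/C(C)=C\[C@H]2[C@H](C#C)[C@H](OC(=O)C(C)C)[C@@H]1O2
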